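The drimane core is cut at C5–C10 (ring A) and C6–C7 (ring B). The feature used is the oxygen pattern around ring B: C6–O and C8 (the exocyclic alkene carbon, taken back to a ketone) are 1,3-related as in an aldol, and C9, between that ketone and C11 at the ester level, is a β-keto ester carbon whose alkylidene terminus is quaternary C10. One amine-catalysed Michael–aldol cascade then folds an acyclic aldehyde into the trans-decalin and sets C5, C6, C9 and C10. The precursor is a C6 aldehyde with the C4 gem-dimethyl group and a silylated C3 carbinol, linked through C2–C1 to the C10 alkylidene of methyl acetoacetate.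

Key step: step 8

Remark on numbering: drimane numbering is used (ring A C1–C5 and C10, ring B C5–C10, C11 on C9, C12 on C8, methyls on C4 and C10); a 12-nordrimane lacks C12. From 14 onwards the C10 methyl is axial, H5 and H9 are axial on the other face, the C6 oxygen and the C9 carbon substituent are equatorial, and the C3 oxygen is axial (cis to H5).

Assumption: the iridium catalyst carrying (S)-SEGPHOS is taken to give the (S)-carbinol 5; the sense is checked on the first batch by Mosher ester analysis and the antipodal ligand is used if it proves opposite.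

Remark on mixtures: 11 and 12 are used as E/Z mixtures (one isomer drawn). C9 of 13 and C8 of 16 and 17 are left undefined because these centres are equilibrated or erased later.

Design remark: the aryl ether is installed only after C8 has become the alkene, so no intermediate carries an aryloxy group β to a ketone.

Step 1
Reactants: 1 5-hydroxypentan-2-one
Product: 2 3-(2-methyl-1,3-dioxolan-2-yl)propan-1-ol
Conditions: HOCH2CH2OH, TsOH·H2O (cat.), toluene, reflux, Dean–Stark
Reagents that add atoms: ethylene glycol, OCCO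
Why: Acid-catalysed ketalisation with azeotropic removal of water converts the ketone (and its cyclic hemiketal form) into the dioxolane, which protects C10 through the redox and boron steps that follow.

Step 2
Reactants: 2 3-(2-methyl-1,3-dioxolan-2-yl)propan-1-ol; 3 3-methylbuta-1,2-diene
Product: 5 (3S)-4,4-dimethyl-1-(2-methyl-1,3-dioxolan-2-yl)hex-5-en-3-ol, via aldehyde 4 (not isolated)
Conditions: 3 (3 equiv), Ir(η3-C3H5)[(S)-SEGPHOS](κ2-C,O-O2CC6H2-4-Cl-3-NO2) (5 mol%, preformed from [Ir(cod)Cl]2), toluene, 60 °C, sealed tube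
Reagents that add atoms: none
Why: Krische-type transfer-hydrogenative tert-prenylation, in which the iridium catalyst oxidises 2 to aldehyde 4, hydrometalates the allene to a 1,1-dimethylallyl iridium species and adds it through a closed six-membered transition state on the aldehyde face chosen by the SEGPHOS ligand, which sets C3 as S next to the new C4 gem-dimethyl carbon.

Step 3
Reactants: 5 (3S)-4,4-dimethyl-1-(2-methyl-1,3-dioxolan-2-yl)hex-5-en-3-ol
Product: 6 tert-butyl{[(3S)-4,4-dimethyl-1-(2-methyl-1,3-dioxolan-2-yl)hex-5-en-3-yl]oxy}dimethylsilane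
Conditions: TBSOTf, 2,6-lutidine, CH2Cl2, −78 to 0 °C
Reagents that add atoms: tert-butyldimethylsilyl triflate, CC(C)(C)[Si](C)(C)OS(=O)(=O)C(F)(F)F
Why: Silyl ether formation with a silyl triflate and a hindered pyridine base is the standard answer to a neopentyl secondary alcohol; the ketal tolerates the brief cold exposure and C3 is not touched.

Step 4
Reactants: 6 tert-butyl{[(3S)-4,4-dimethyl-1-(2-methyl-1,3-dioxolan-2-yl)hex-5-en-3-yl]oxy}dimethylsilane
Product: 8 (4S)-4-(tert-butyldimethylsilyloxy)-3,3-dimethyl-6-(2-methyl-1,3-dioxolan-2-yl)hexan-1-ol, via alkylborane 7 (not isolated)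
Conditions: 9-BBN, THF, 0 to 60 °C; then NaOH, H2O2, 0 °C to rt
Reagents that add atoms: hydrogen peroxide, OO; 9-borabicyclo[3.3.1]nonane, B1C2CCCC1CCC2 (its boron unit stays only in 7)
Why: Anti-Markovnikov hydroboration–oxidation, in which 9-BBN places boron on the terminal carbon of the neopentyl vinyl group and basic peroxide turns the C–B bond of 7 into the C6 hydroxyl, with the ketal and the silyl ether unaffected.

Step 5
Reactants: 8 (4S)-4-(tert-butyldimethylsilyloxy)-3,3-dimethyl-6-(2-methyl-1,3-dioxolan-2-yl)hexan-1-ol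
Product: 9 (5S)-5-(tert-butyldimethylsilyloxy)-8-hydroxy-6,6-dimethyloctan-2-one
Conditions: PPTS, acetone–H2O (10:1), 55 °C
Reagents that add atoms: water, O
Why: Mild acid-catalysed ketal hydrolysis frees the C10 methyl ketone; PPTS is too weak to cleave the hindered secondary TBS ether, and the hydroxyl, seven atoms away, cannot trap the ketone as a stable hemiketal.

Step 6
Reactants: 9 (5S)-5-(tert-butyldimethylsilyloxy)-8-hydroxy-6,6-dimethyloctan-2-one; 10 methyl acetoacetate
Product: 11 methyl (6S)-2-acetyl-6-(tert-butyldimethylsilyloxy)-9-hydroxy-3,7,7-trimethylnon-2-enoate (E/Z mixture)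
Conditions: 10 (1.5 equiv), TiCl4 (3 equiv), pyridine (6 equiv), THF–CH2Cl2, 0 °C to rt
Reagents that add atoms: none
Why: Knoevenagel condensation under TiCl4–pyridine (Lehnert) conditions, in which the titanium enolate of 10 adds to the ketone and the titanium aldolate eliminates; one equivalent of TiCl4 is spent on the hydroxyl as an alkoxide that the work-up hydrolyses, and the alkene isomers need not be separated because C9 becomes an epimerisable sp3 centre in step 8.

Step 7
Reactants: 11 methyl (6S)-2-acetyl-6-(tert-butyldimethylsilyloxy)-9-hydroxy-3,7,7-trimethylnon-2-enoate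
Product: 12 methyl (6S)-2-acetyl-6-(tert-butyldimethylsilyloxy)-3,7,7-trimethyl-9-oxonon-2-enoate (E/Z mixture)
Conditions: TEMPO (10 mol%), PhI(OAc)2, CH2Cl2, rt
Reagents that add atoms: none
Why: Oxoammonium-mediated (TEMPO) alcohol oxidation stops at the aldehyde and runs without base, so the alkylidene acetoacetate is not deconjugated and the silyl ether is safe.

Step 8
Reactants: 12 methyl (6S)-2-acetyl-6-(tert-butyldimethylsilyloxy)-3,7,7-trimethyl-9-oxonon-2-enoate
Product: 14 methyl (3S,5S,6R,9S,10R)-3-(tert-butyldimethylsilyloxy)-6-hydroxy-8-oxo-12-nordriman-11-oate, via ring A keto aldehyde 13 (not isolated)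
Conditions: (S)-α,α-diphenylprolinol trimethylsilyl ether (20 mol%), PhCO2H (20 mol%), toluene (0.05 M), rt; pH 7 buffer work-up
Reagents that add atoms: none
Why: The secondary amine condenses with the C6 aldehyde of 12 to an E-enamine whose C5 adds to C10 of the alkylidene acetoacetate, hydrolysis releases 13, and the methyl ketone of 13, enolised towards C7, adds to the C6 aldehyde. The closest known chemistry is the diarylprolinol silyl ether catalysed intramolecular Michael addition of aldehydes to doubly activated alkenes, coupled to the Robinson-type aldol closure of an acetoacetate methyl group known from amine-catalysed Michael–aldol routes to hydroxycyclohexanones; formation of a quaternary carbon in the Michael step is the part with thin precedent. Ring A closes 6-exo-trig through a chair, and ring B closes 6-(enolendo)-exo-trig, the C7=C8 enol lying inside the new ring. C5 is set by the (S)-catalyst, whose diphenyl(silyloxy)methyl arm blocks one enamine face; C10 is set by the chair that places the large C9 unit equatorial and the methyl axial, anti to H5 (trans fusion); C6 and C9 settle to equatorial hydroxyl and ester by reversible aldol addition and β-keto ester enolisation. The step needs reagent control over the existing C3 centre, whose silyloxy group has to stand axial in this fold, and this is secured because that position meets only H1 and H5 and is gauche to one C4 methyl instead of two, while the C4 gem-dimethyl group and the two acceptor groups on C9 drive the congested C5–C10 closure. It also needs the enamine to form at the aldehyde and the aldol to stop before dehydration, which the far higher reactivity of the aldehyde towards the amine, the weak acid co-catalyst, room temperature and a neutral work-up should secure.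

Step 9
Reactants: 14 methyl (3S,5S,6R,9S,10R)-3-(tert-butyldimethylsilyloxy)-6-hydroxy-8-oxo-12-nordriman-11-oate
Product: 15 methyl (3S,5S,6R,9S,10R)-3-(tert-butyldimethylsilyloxy)-8-oxo-6-(triethylsilyloxy)-12-nordriman-11-oate
Conditions: TESOTf (1.2 equiv), 2,6-lutidine, CH2Cl2, −78 °C
Reagents that add atoms: triethylsilyl triflate, CC[Si](CC)(CC)OS(=O)(=O)C(F)(F)F
Why: Silylation with a silyl triflate at −78 °C caps the hindered equatorial C6 hydroxyl under conditions too cold and too weakly basic for dehydration or retro-aldol cleavage, so the β-hydroxy ketone is gone before any hydride or base is used.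

Step 10
Reactants: 15 methyl (3S,5S,6R,9S,10R)-3-(tert-butyldimethylsilyloxy)-8-oxo-6-(triethylsilyloxy)-12-nordriman-11-oate
Product: 16 (3S,5S,6R,9R,10R)-3-(tert-butyldimethylsilyloxy)-6-(triethylsilyloxy)-12-nordrimane-8,11-diol (C8 epimers)
Conditions: LiAlH4 (excess, inverse addition), THF, −20 to 0 °C; aqueous potassium sodium tartrate work-up
Reagents that add atoms: none
Why: Hydride reduction with LiAlH4 takes the ester to the C11 primary alcohol and the ketone to a C8 carbinol whose configuration does not matter because C8 is re-oxidised; cold inverse addition limits enolate formation and both silyl ethers are stable to the reagent.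

Step 11
Reactants: 16 (3S,5S,6R,9R,10R)-3-(tert-butyldimethylsilyloxy)-6-(triethylsilyloxy)-12-nordrimane-8,11-diol
Product: 17 (3S,5S,6R,9R,10R)-3-(tert-butyldimethylsilyloxy)-6,11-bis(triethylsilyloxy)-12-nordriman-8-ol (C8 epimers)
Conditions: TESCl (1.1 equiv), imidazole, CH2Cl2, −20 °C
Reagents that add atoms: chlorotriethylsilane, CC[Si](Cl)(CC)CC
Why: Selective silylation works because a primary hydroxyl reacts with TESCl far faster than the secondary C8 hydroxyl, which is flanked by C9 and faces the axial C10 methyl across the ring.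

Step 12
Reactants: 17 (3S,5S,6R,9R,10R)-3-(tert-butyldimethylsilyloxy)-6,11-bis(triethylsilyloxy)-12-nordriman-8-ol
Product: 18 (3S,5S,6R,9R,10R)-3-(tert-butyldimethylsilyloxy)-6,11-bis(triethylsilyloxy)-12-nordriman-8-one
Conditions: DMP, pyridine, CH2Cl2, 0 °C to rt
Reagents that add atoms: none
Why: Dess–Martin oxidation restores the C8 ketone under buffered conditions, so neither β-silyloxy group is eliminated and the equatorial C9 substituent is retained.

Step 13
Reactants: 18 (3S,5S,6R,9R,10R)-3-(tert-butyldimethylsilyloxy)-6,11-bis(triethylsilyloxy)-12-nordriman-8-one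
Product: 19 (3S,5S,6R,9R,10S)-3-(tert-butyldimethylsilyloxy)-6,11-bis(triethylsilyloxy)drim-8(12)-ene
Conditions: Zn, CH2Br2, TiCl4 (pre-aged reagent), THF–CH2Cl2, 0 °C to rt
Reagents that add atoms: dibromomethane, BrCBr
Why: Takai–Lombardo methylenation uses a non-basic zinc–titanium methylene reagent that converts hindered, enolisable ketones into 1,1-disubstituted alkenes without epimerising C9 or expelling the β-silyloxy groups, which gives the C8=C12 alkene.

Step 14
Reactants: 19 (3S,5S,6R,9R,10S)-3-(tert-butyldimethylsilyloxy)-6,11-bis(triethylsilyloxy)drim-8(12)-ene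
Product: 20 (3S,5S,6R,9R,10S)-3-(tert-butyldimethylsilyloxy)drim-8(12)-ene-6,11-diol
Conditions: PPTS, MeOH–CH2Cl2, rt
Reagents that add atoms: none
Why: Acid-catalysed methanolysis removes both triethylsilyl ethers, which are far more labile than the hindered neopentyl TBS ether at C3, under conditions too mild to move the exocyclic alkene.

Step 15
Reactants: 20 (3S,5S,6R,9R,10S)-3-(tert-butyldimethylsilyloxy)drim-8(12)-ene-6,11-diol; 21 umbelliferone (7-hydroxy-2H-chromen-2-one)
Product: 22 7-{[(3S,5S,6R,9R,10S)-3-(tert-butyldimethylsilyloxy)-6-hydroxydrim-8(12)-en-11-yl]oxy}-2H-chromen-2-one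
Conditions: PPh3, DIAD, THF, 0 °C to rt
Reagents that add atoms: none
Why: Mitsunobu etherification, in which the acidic phenol of 21 displaces the oxyphosphonium ion formed at the primary C11 hydroxyl while the hindered secondary C6 hydroxyl stays out; since C8 is no longer a carbonyl, the new aryl ether has no β-elimination pathway.

Step 16
Reactants: 22 7-{[(3S,5S,6R,9R,10S)-3-(tert-butyldimethylsilyloxy)-6-hydroxydrim-8(12)-en-11-yl]oxy}-2H-chromen-2-one
Product: 23 7-{[(3S,5S,6R,9R,10S)-6-acetoxy-3-(tert-butyldimethylsilyloxy)drim-8(12)-en-11-yl]oxy}-2H-chromen-2-one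
Conditions: Ac2O, DMAP, pyridine, rt to 40 °C
Reagents that add atoms: acetic anhydride, CC(=O)OC(C)=O
Why: DMAP-catalysed acylation of the only free hydroxyl, the equatorial C6–OH, gives the acetate; the lactone and the aryl ether are inert.

Step 17
Reactants: 23 7-{[(3S,5S,6R,9R,10S)-6-acetoxy-3-(tert-butyldimethylsilyloxy)drim-8(12)-en-11-yl]oxy}-2H-chromen-2-one
Product: 24 isofeterin, 7-{[(3S,5S,6R,9R,10S)-6-acetoxy-3-hydroxydrim-8(12)-en-11-yl]oxy}-2H-chromen-2-one
Conditions: HF (48% aq.), MeCN, 0 °C to rt
Reagents that add atoms: none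
Why: Fluoride-driven desilylation with aqueous HF cleaves the hindered C3 silyl ether without base, so the acetate neither migrates nor hydrolyses and the lactone and the exocyclic alkene are untouched.

Compound list
1 | 5-hydroxypentan-2-one | CC(=O)CCCO | starting material
2 | 3-(2-methyl-1,3-dioxolan-2-yl)propan-1-ol | CC1(CCCO)OCCO1 | intermediate
3 | 3-methylbuta-1,2-diene | CC(C)=C=C | starting material
4 | 3-(2-methyl-1,3-dioxolan-2-yl)propanal | CC1(CCC=O)OCCO1 | intermediate (not isolated)
5 | (3S)-4,4-dimethyl-1-(2-methyl-1,3-dioxolan-2-yl)hex-5-en-3-ol | C=CC(C)(C)[C@@H](O)CCC1(C)OCCO1 | intermediate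
6 | tert-butyl{[(3S)-4,4-dimethyl-1-(2-methyl-1,3-dioxolan-2-yl)hex-5-en-3-yl]oxy}dimethylsilane | C=CC(C)(C)[C@@H](O[Si](C)(C)C(C)(C)C)CCC1(C)OCCO1 | intermediate
7 | 9-[(4S)-4-(tert-butyldimethylsilyloxy)-3,3-dimethyl-6-(2-methyl-1,3-dioxolan-2-yl)hexyl]-9-borabicyclo[3.3.1]nonane | C1CCC2CCCC1B2CCC(C)(C)[C@@H](O[Si](C)(C)C(C)(C)C)CCC1(C)OCCO1 | intermediate (not isolated)
8 | (4S)-4-(tert-butyldimethylsilyloxy)-3,3-dimethyl-6-(2-methyl-1,3-dioxolan-2-yl)hexan-1-ol | OCCC(C)(C)[C@@H](O[Si](C)(C)C(C)(C)C)CCC1(C)OCCO1 | intermediate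
9 | (5S)-5-(tert-butyldimethylsilyloxy)-8-hydroxy-6,6-dimethyloctan-2-one | OCCC(C)(C)[C@@H](O[Si](C)(C)C(C)(C)C)CCC(C)=O | intermediate
10 | methyl acetoacetate | CC(=O)CC(=O)OC | starting material
11 | methyl (6S)-2-acetyl-6-(tert-butyldimethylsilyloxy)-9-hydroxy-3,7,7-trimethylnon-2-enoate (E/Z mixture, one isomer drawn) | OCCC(C)(C)[C@@H](O[Si](C)(C)C(C)(C)C)CC/C(C)=C(/C(C)=O)C(=O)OC | intermediate
12 | methyl (6S)-2-acetyl-6-(tert-butyldimethylsilyloxy)-3,7,7-trimethyl-9-oxonon-2-enoate (E/Z mixture, one isomer drawn; key-step precursor) | O=CCC(C)(C)[C@@H](O[Si](C)(C)C(C)(C)C)CC/C(C)=C(/C(C)=O)C(=O)OC | intermediate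
13 | methyl 2-[(1R,2S,4S)-4-(tert-butyldimethylsilyloxy)-2-formyl-1,3,3-trimethylcyclohexyl]-3-oxobutanoate (C2 of the butanoate epimerisable) | O=C[C@@H]1C(C)(C)[C@@H](O[Si](C)(C)C(C)(C)C)CC[C@@]1(C)C(C(C)=O)C(=O)OC | intermediate (not isolated)
14 | methyl (3S,5S,6R,9S,10R)-3-(tert-butyldimethylsilyloxy)-6-hydroxy-8-oxo-12-nordriman-11-oate (key-step product) | O=C1C[C@@H](O)[C@@H]2C(C)(C)[C@@H](O[Si](C)(C)C(C)(C)C)CC[C@@]2(C)[C@@H]1C(=O)OC | intermediate
15 | methyl (3S,5S,6R,9S,10R)-3-(tert-butyldimethylsilyloxy)-8-oxo-6-(triethylsilyloxy)-12-nordriman-11-oate | O=C1C[C@@H](O[Si](CC)(CC)CC)[C@@H]2C(C)(C)[C@@H](O[Si](C)(C)C(C)(C)C)CC[C@@]2(C)[C@@H]1C(=O)OC | intermediate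
16 | (3S,5S,6R,9R,10R)-3-(tert-butyldimethylsilyloxy)-6-(triethylsilyloxy)-12-nordrimane-8,11-diol (C8 epimers) | OC1C[C@@H](O[Si](CC)(CC)CC)[C@@H]2C(C)(C)[C@@H](O[Si](C)(C)C(C)(C)C)CC[C@@]2(C)[C@@H]1CO | intermediate
17 | (3S,5S,6R,9R,10R)-3-(tert-butyldimethylsilyloxy)-6,11-bis(triethylsilyloxy)-12-nordriman-8-ol (C8 epimers) | OC1C[C@@H](O[Si](CC)(CC)CC)[C@@H]2C(C)(C)[C@@H](O[Si](C)(C)C(C)(C)C)CC[C@@]2(C)[C@@H]1CO[Si](CC)(CC)CC | intermediate
18 | (3S,5S,6R,9R,10R)-3-(tert-butyldimethylsilyloxy)-6,11-bis(triethylsilyloxy)-12-nordriman-8-one | O=C1C[C@@H](O[Si](CC)(CC)CC)[C@@H]2C(C)(C)[C@@H](O[Si](C)(C)C(C)(C)C)CC[C@@]2(C)[C@@H]1CO[Si](CC)(CC)CC | intermediate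
19 | (3S,5S,6R,9R,10S)-3-(tert-butyldimethylsilyloxy)-6,11-bis(triethylsilyloxy)drim-8(12)-ene | C=C1C[C@@H](O[Si](CC)(CC)CC)[C@@H]2C(C)(C)[C@@H](O[Si](C)(C)C(C)(C)C)CC[C@@]2(C)[C@@H]1CO[Si](CC)(CC)CC | intermediate
20 | (3S,5S,6R,9R,10S)-3-(tert-butyldimethylsilyloxy)drim-8(12)-ene-6,11-diol | C=C1C[C@@H](O)[C@@H]2C(C)(C)[C@@H](O[Si](C)(C)C(C)(C)C)CC[C@@]2(C)[C@@H]1CO | intermediate
21 | umbelliferone (7-hydroxy-2H-chromen-2-one) | Oc1ccc2ccc(=O)oc2c1 | starting material
22 | 7-{[(3S,5S,6R,9R,10S)-3-(tert-butyldimethylsilyloxy)-6-hydroxydrim-8(12)-en-11-yl]oxy}-2H-chromen-2-one | C=C1C[C@@H](O)[C@@H]2C(C)(C)[C@@H](O[Si](C)(C)C(C)(C)C)CC[C@@]2(C)[C@@H]1COc1ccc2ccc(=O)oc2c1 | intermediate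
23 | 7-{[(3S,5S,6R,9R,10S)-6-acetoxy-3-(tert-butyldimethylsilyloxy)drim-8(12)-en-11-yl]oxy}-2H-chromen-2-one | C=C1C[C@@H](OC(C)=O)[C@@H]2C(C)(C)[C@@H](O[Si](C)(C)C(C)(C)C)CC[C@@]2(C)[C@@H]1COc1ccc2ccc(=O)oc2c1 | intermediate
24 | isofeterin, 7-{[(3S,5S,6R,9R,10S)-6-acetoxy-3-hydroxydrim-8(12)-en-11-yl]oxy}-2H-chromen-2-one | C=C1C[C@@H](OC(C)=O)[C@@H]2C(C)(C)[C@@H](O)CC[C@@]2(C)[C@@H]1COc1ccc2ccc(=O)oc2c1 | target

Total step count: 17. Longest linear sequence: 17 steps (from 1; compounds 3, 10 and 21 enter as bought).

Steps most likely to fail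

Step 8. The C5–C10 bond may form too slowly at the congested, twisted tetrasubstituted acceptor, so that deconjugation of the alkylidene acetoacetate, self-condensation of the aldehyde or dehydration of the aldol take over; the C3 centre may also erode catalyst control of the ring A fold. The fallback sets out from 12, separates the two ring closures and uses a stoichiometric chiral enamine. Aldehyde 12 is condensed with (S)-2-(methoxymethyl)pyrrolidine (molecular sieves, benzene) to the isolated pyrrolidine enamine F1. F1 is cyclised by warming in MeCN with MgBr2·OEt2, which chelates and activates the 1,3-dicarbonyl acceptor; this is a Stork-type enamine Michael addition, and the (S)-auxiliary shields the same enamine face as the catalyst. Aqueous acetic acid hydrolysis gives keto aldehyde 13, now isolated, and ring B is closed separately with catalytic pyrrolidinium acetate in THF at 0 °C. This comes back to the route at 14.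

Step 6. Titanation of the free primary hydroxyl and slow addition to the methyl ketone may leave the condensation incomplete or divert it to the deconjugated isomer. The fallback sets out from 9 and masks the hydroxyl. Silylation at the primary oxygen (TBSCl, imidazole, DMF) gives the keto bis-silyl ether F2. F2 is condensed with 10 by the TiCl4–pyridine protocol, now with no alkoxide consuming the Lewis acid and with room to warm the mixture, to give the bis-silyl alkylidene acetoacetate F3. HF·pyridine in THF–pyridine at 0 °C then removes only the primary silyl group. This comes back to the route at 11.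

Step 15. Displacement at the congested oxyphosphonium ion on C11 (β-branched, next to quaternary C10) may be slow, so that the betaine is lost to alkylation of the hydrazide or to elimination. The fallback sets out from 20 and replaces the redox condensation by activation and displacement. Appel conditions (I2, PPh3, imidazole, CH2Cl2) convert the primary hydroxyl selectively into the C11 iodide F4, and F4 is etherified with 21 and Cs2CO3 in DMF at 60 °C (Williamson synthesis). This comes back to the route at 22.

Further compounds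
F1 | step 8 | methyl (6S,8E)-2-acetyl-6-(tert-butyldimethylsilyloxy)-9-[(2S)-2-(methoxymethyl)pyrrolidin-1-yl]-3,7,7-trimethylnona-2,8-dienoate | COC[C@@H]1CCCN1/C=C/C(C)(C)[C@@H](O[Si](C)(C)C(C)(C)C)CC/C(C)=C(/C(C)=O)C(=O)OC
F2 | step 6 | (5S)-5,8-bis(tert-butyldimethylsilyloxy)-6,6-dimethyloctan-2-one | CC(C)(C)[Si](C)(C)OCCC(C)(C)[C@@H](O[Si](C)(C)C(C)(C)C)CCC(C)=O
F3 | step 6 | methyl (6S)-2-acetyl-6,9-bis(tert-butyldimethylsilyloxy)-3,7,7-trimethylnon-2-enoate (E/Z mixture) | CC(C)(C)[Si](C)(C)OCCC(C)(C)[C@@H](O[Si](C)(C)C(C)(C)C)CC/C(C)=C(/C(C)=O)C(=O)OC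
F4 | step 15 | (3S,5S,6R,9R,10R)-3-(tert-butyldimethylsilyloxy)-11-iododrim-8(12)-en-6-ol | C=C1C[C@@H](O)[C@@H]2C(C)(C)[C@@H](O[Si](C)(C)C(C)(C)C)CC[C@@]2(C)[C@@H]1CI
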